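**Retrosynthetic overview**
1. Target 16 ⇒ α-onocerin 14: one exocyclic methylene is epoxidised and the 8,26-epoxide closes onto the other, forming C8–C27 and C14–O (ring C and the oxolane, formed last).
2. 14 ⇒ C2-symmetric 8,14-diketone 13 by double methylenation (adds C26 and C27).
3. 13 ⇒ acyclic bis-epoxide bis(silyl enol ether) 12 by two-directional epoxy-polyene bicyclisation (rings A/B and D/E formed together).
4. 12 ⇒ 2 × acylsilane 8 + 2 × vinyllithium + I2 (C8–C9 twice, C11–C12 once).
5. 8 ⇒ acetyltrimethylsilane 6 + (S)-epoxygeranyl bromide 5, the latter from Shi epoxidation of geranyl acetate 1 (the only source of chirality).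

Assumption: the SMILES is read as 14β,26-epoxyserratane-3β,21α-diol (C30H50O3); vinyllithium is used as a pre-made, titrated stock solution and the ent-Shi ketone as a purchased catalyst.

**Step 1**
Reactants: 1 geranyl acetate
Product: 2 (S)-6,7-epoxygeranyl acetate
Conditions: ent-Shi ketone (L-fructose-derived, 30 mol %), Oxone, K2CO3, Bu4NHSO4 (cat.), Na2B4O7–Na2EDTA buffer, MeCN–DMM–H2O, 0 °C
Reagents that add atoms: potassium peroxymonosulfate (Oxone), [K+].[O-]S(=O)(=O)OO
Why: Shi asymmetric epoxidation (chiral dioxirane organocatalysis, no metal catalyst): the allylic acetate deactivates the 2,3-alkene so only the 6,7-alkene reacts, and the spiro transition state of the ent-Shi ketone gives the (S)-epoxide (expected about 90–95% ee), which later becomes C3 and C21.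

**Step 2**
Reactants: 2 (S)-6,7-epoxygeranyl acetate
Product: 3 (S)-6,7-epoxygeraniol
Conditions: K2CO3 (0.2 equiv), MeOH, 0 °C → rt
Reagents that add atoms: none
Why: base-catalysed transesterification (methanolysis) removes the acetate without opening the trisubstituted epoxide.

**Step 3**
Reactants: 3 (S)-6,7-epoxygeraniol
Product: 5 (S)-6,7-epoxygeranyl bromide, via epoxygeranyl mesylate 4 (not isolated)
Conditions: MsCl, Et3N, THF, −45 °C; then LiBr, THF, −45 → 0 °C; used crude
Reagents that add atoms: lithium bromide, [Li+].[Br-]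
Why: mesylation followed by SN2 (Finkelstein-type) displacement at the primary allylic carbon proceeds at low temperature without allylic transposition and leaves the epoxide and E-alkene intact.

**Step 4**
Reactants: 5 (S)-6,7-epoxygeranyl bromide; 6 acetyltrimethylsilane
Product: 8 (4E)-7-[(2S)-3,3-dimethyloxiran-2-yl]-5-methyl-1-(trimethylsilyl)hept-4-en-1-one, via lithium enolate 7 (not isolated)
Conditions: 6, LDA, THF, −78 °C; then 5, DMPU, −78 → −40 °C
Reagents that add atoms: none
Why: SN2 alkylation of the kinetic lithium enolate of an acylsilane (only one enolisable position) by a reactive primary allylic bromide forms the C6–C7 bond and creates no stereocentre.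

**Step 5**
Reactants: 8 acylsilane (2 equiv)
Product: 12 (3S,6E,10Z,14Z,18E,22S)-2,3:22,23-diepoxy-2,6,19,23-tetramethyl-10,15-bis(trimethylsilyloxy)tetracosa-6,10,14,18-tetraene, via lithium alkoxide 9 (not isolated), via siloxyallyllithium 10 (not isolated), via allylic iodide 11 (not isolated)
Conditions: CH2=CHLi (1.05 equiv), Et2O, −78 °C; THF, −78 → −45 °C; I2 (0.5 equiv), THF, −78 °C; NaHCO3/Na2S2O3 work-up, used after filtration through Et3N-deactivated silica
Reagents that add atoms: vinyllithium, [Li]C=C
Why: four-component coupling by 1,2-addition of vinyllithium to the acylsilane, 1,2-Brook rearrangement to the chelated siloxyallyl anion and iodine-mediated oxidative γ,γ-dimerisation gives the Z,Z-bis(enol ether) with the C11–C12 bond; homodimerisation also raises the ee of the C2 series to above 99% because the minor enantiomer ends up mainly in a meso-type diastereomer that is removed at 13.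

**Step 6**
Reactants: 12 bis-epoxide bis(silyl enol ether)
Product: 13 3β,21α-dihydroxy-26,27-dinor-8,14-secogammacerane-8,14-dione (C2-symmetric diketodiol)
Conditions: MeAlCl2 (5 equiv), CH2Cl2, −94 → −78 °C; aq. citric acid work-up; recrystallisation
Reagents that add atoms: none
Why: Lewis-acid-initiated epoxy-polyene bicyclisation at both ends with Mukaiyama-type termination by the silyl enol ethers proceeds through chair–chair transition states with anti addition across the E-alkenes, so each (S)-epoxide dictates 3β-OH, 5α-H and 10β-Me, and the Z-enol ether gives the equatorial side chain at C9/C13 (9α-H, also the thermodynamic α-keto epimer).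

**Step 7**
Reactants: 13 diketodiol
Product: 14 α-onocerin [8,14-secogammacera-8(26),14(27)-diene-3β,21α-diol]
Conditions: Ph3PCH3Br (8 equiv), KOtBu (7.5 equiv), PhMe, 90 °C
Reagents that add atoms: methyltriphenylphosphonium bromide (as its ylide), C[P+](c1ccccc1)(c1ccccc1)c1ccccc1.[Br-]
Why: Wittig methylenation with excess ylide converts both hindered ketones into exocyclic methylenes, the free hydroxyls being carried as inert alkoxides and C9/C13 already sitting in the stable equatorial configuration.

**Step 8**
Reactants: 14 α-onocerin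
Product: 16 14β,26-epoxyserratane-3β,21α-diol (target), via 8α,26-epoxy-α-onocerin 15 (not isolated)
Conditions: mCPBA (1.0 equiv, added over 2 h), HFIP–CH2Cl2 (1:2), −20 → 0 °C
Reagents that add atoms: mCPBA, OOC(=O)c1cccc(Cl)c1
Why: Proposed new method: one-pot desymmetrising mono-epoxidation and intramolecular epoxide–alkene formal (3+2) cycloaddition, in which mCPBA epoxidises one of the two homotopic methylenes, HFIP (with the m-chlorobenzoic acid formed) ionises the tertiary C8–O bond, C27 of the second methylene attacks the C8 cation on its equatorial α face (anti to the axial 10β-methyl, setting C8), and the resulting C14 cation is captured 5-exo by the C26 oxygen from the only face the bicyclo[4.2.1] bridge allows (setting 14β), the ring closure consuming the second alkene so that over-epoxidation is self-limiting; closest known reaction types are the HFIP/acid-promoted formal (3+2) annulation of epoxides with alkenes to tetrahydrofurans and the oxygen-return (bridged ether) pathway of interrupted epoxy-polyene cyclisations.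

**Compound list**
1 | geranyl acetate, (2E)-3,7-dimethylocta-2,6-dien-1-yl acetate | CC(C)=CCC/C(C)=C/COC(C)=O | starting material
2 | (S)-6,7-epoxygeranyl acetate, (2E)-5-[(2S)-3,3-dimethyloxiran-2-yl]-3-methylpent-2-en-1-yl acetate | CC1(C)O[C@H]1CC/C(C)=C/COC(C)=O | intermediate
3 | (S)-6,7-epoxygeraniol | CC1(C)O[C@H]1CC/C(C)=C/CO | intermediate
4 | (S)-6,7-epoxygeranyl methanesulfonate (not isolated) | CC1(C)O[C@H]1CC/C(C)=C/COS(C)(=O)=O | intermediate
5 | (S)-6,7-epoxygeranyl bromide | CC1(C)O[C@H]1CC/C(C)=C/CBr | intermediate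
6 | acetyltrimethylsilane, 1-(trimethylsilyl)ethan-1-one | CC(=O)[Si](C)(C)C | starting material
7 | lithium 1-(trimethylsilyl)ethen-1-olate (not isolated) | C=C(O[Li])[Si](C)(C)C | intermediate
8 | (4E)-7-[(2S)-3,3-dimethyloxiran-2-yl]-5-methyl-1-(trimethylsilyl)hept-4-en-1-one | CC1(C)O[C@H]1CC/C(C)=C/CCC(=O)[Si](C)(C)C | intermediate
9 | lithium alkoxide of (6E)-9-[(2S)-3,3-dimethyloxiran-2-yl]-7-methyl-3-(trimethylsilyl)nona-1,6-dien-3-ol, C3 epimers (not isolated) | CC1(C)O[C@H]1CC/C(C)=C/CCC(O[Li])(C=C)[Si](C)(C)C | intermediate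
10 | Brook-rearranged siloxyallyllithium, drawn as the 3-lithio-3-(trimethylsilyloxy)-1-ene form (not isolated) | CC1(C)O[C@H]1CC/C(C)=C/CCC([Li])(C=C)O[Si](C)(C)C | intermediate
11 | (Z)-γ-iodo silyl enol ether, (2Z,6E)-9-[(2S)-3,3-dimethyloxiran-2-yl]-1-iodo-7-methyl-3-(trimethylsilyloxy)nona-2,6-diene (not isolated) | CC1(C)O[C@H]1CC/C(C)=C/CC/C(O[Si](C)(C)C)=C/CI | intermediate
12 | (3S,6E,10Z,14Z,18E,22S)-2,3:22,23-diepoxy-2,6,19,23-tetramethyl-10,15-bis(trimethylsilyloxy)tetracosa-6,10,14,18-tetraene | CC1(C)O[C@H]1CC/C(C)=C/CC/C(O[Si](C)(C)C)=C/CC/C=C(O[Si](C)(C)C)/CC/C=C(C)/CC[C@@H]1OC1(C)C | intermediate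
13 | 3β,21α-dihydroxy-26,27-dinor-8,14-secogammacerane-8,14-dione; two trans-decalones (3β-OH, 4,4,10-trimethyl, 5α-H, 9α-H, 8-oxo) joined C9–CH2CH2–C13 | CC1(C)[C@@H](O)CC[C@@]2(C)[C@H]1CCC(=O)[C@@H]2CC[C@H]1C(=O)CC[C@H]2C(C)(C)[C@@H](O)CC[C@]12C | intermediate
14 | α-onocerin, 8,14-secogammacera-8(26),14(27)-diene-3β,21α-diol | CC1(C)[C@@H](O)CC[C@@]2(C)[C@H]1CCC(=C)[C@@H]2CC[C@H]1C(=C)CC[C@H]2C(C)(C)[C@@H](O)CC[C@]12C | intermediate
15 | 8α,26-epoxy-8,14-secogammacer-14(27)-ene-3β,21α-diol, spiro-oxirane with O α and CH2 β (not isolated) | CC1(C)[C@@H](O)CC[C@@]2(C)[C@H]1CC[C@]3(CO3)[C@@H]2CC[C@H]1C(=C)CC[C@H]2C(C)(C)[C@@H](O)CC[C@]12C | intermediate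
16 | 14β,26-epoxyserratane-3β,21α-diol | CC1(C)[C@@H](O)CC[C@@]2(C)[C@H]1CC[C@]13CO[C@@]4(CC[C@H]5C(C)(C)[C@@H](O)CC[C@]5(C)[C@H]4CC[C@@H]12)C3 | target

**Step count and risks**
Total steps: 8. Longest linear sequence: 8 (1 → 16); 6 enters at step 4.

Step 8 (the proposed new cascade) is the most likely to fail. The C8 cation may rearrange to the C26 aldehyde (Meinwald), lose a proton to an allylic alcohol, or the epoxide may open in a concerted anti fashion and give the C8 epimer. A 26-hydroxyserrat-14-ene formed by proton loss after C–C closure should still funnel to 16 by acid-mediated hydroalkoxylation. The fallback uses known chemistry, sets out from 13 and returns at 16. A one-sided Wittig methylenation (1.1 equiv ylide; 13 and 14 recovered and recycled) gives 3β,21α-dihydroxy-26-nor-8,14-secogammacer-14(27)-en-8-one, the keto-alkene F1. Corey–Chaykovsky reaction with dimethylsulfoxonium methylide (NaH, DMSO–THF) delivers CH2 equatorially to give the 8β,26-epoxide F2 (oxygen axial, β). BF3·OEt2 in CH2Cl2 at −78 °C then effects the classical anti epoxide–olefin closure, with C27 attacking from the α face opposite the departing oxygen and the alkoxide returning to C14, to give 16.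

Step 6 (double bicyclisation terminated by trimethylsilyl enol ethers) may suffer premature desilylation or stop after one ring. The fallback sets out from 12 and returns at 14, bypassing 13 and step 7. CsF/PhNTf2 in DME converts both enol ethers with retention into the (Z,Z)-bis(enol triflate) F3. Pd(PPh3)4-catalysed Kumada coupling with Me3SiCH2MgCl gives the bis(allylsilane) F4. MeAlCl2 in CH2Cl2 at −94 °C then gives the allylsilane-terminated tetracyclisation, which installs both exocyclic methylenes directly.

Step 5 (oxidative γ,γ-dimerisation of the TMS-siloxyallyl anion) may give α-coupling or lose the labile silyl groups. The fallback sets out from 8 and returns at 12. 1,4-Bis(phenylsulfonyl)butane is dilithiated (2 n-BuLi, THF, −78 °C) and adds to two molecules of 8 to give the bis(β-sulfonyl α-silyl lithium alkoxide) F5. On warming, Brook rearrangement and β-elimination of benzenesulfinate form both C8=C9 enol ethers with the four-carbon C9–C13 unit delivered in one piece. Any E-enol ether is tolerable because C9/C13 in 13 can be equilibrated (K2CO3, MeOH) to the equatorial configuration.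

**Further compounds**
F1 | step 8 | 3β,21α-dihydroxy-26-nor-8,14-secogammacer-14(27)-en-8-one | CC1(C)[C@@H](O)CC[C@@]2(C)[C@H]1CCC(=O)[C@@H]2CC[C@H]1C(=C)CC[C@H]2C(C)(C)[C@@H](O)CC[C@]12C
F2 | step 8 | 8β,26-epoxy-8,14-secogammacer-14(27)-ene-3β,21α-diol (spiro-oxirane, O β, CH2 α) | CC1(C)[C@@H](O)CC[C@@]2(C)[C@H]1CC[C@@]3(CO3)[C@@H]2CC[C@H]1C(=C)CC[C@H]2C(C)(C)[C@@H](O)CC[C@]12C
F3 | step 6 | (3S,6E,10Z,14Z,18E,22S)-2,3:22,23-diepoxy-2,6,19,23-tetramethyltetracosa-6,10,14,18-tetraene-10,15-diyl bis(trifluoromethanesulfonate) | CC1(C)O[C@H]1CC/C(C)=C/CC/C(OS(=O)(=O)C(F)(F)F)=C/CC/C=C(OS(=O)(=O)C(F)(F)F)/CC/C=C(C)/CC[C@@H]1OC1(C)C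
F4 | step 6 | (3S,6E,10Z,14Z,18E,22S)-2,3:22,23-diepoxy-2,6,19,23-tetramethyl-10,15-bis[(trimethylsilyl)methyl]tetracosa-6,10,14,18-tetraene | CC1(C)O[C@H]1CC/C(C)=C/CC/C(C[Si](C)(C)C)=C/CC/C=C(C[Si](C)(C)C)/CC/C=C(C)/CC[C@@H]1OC1(C)C
F5 | step 5 | dilithium bis-alkoxide from double addition of 1,4-dilithio-1,4-bis(phenylsulfonyl)butane to 8 (new stereocentres undefined, not isolated) | CC1(C)O[C@H]1CC/C(C)=C/CCC(O[Li])([Si](C)(C)C)C(S(=O)(=O)c1ccccc1)CCC(S(=O)(=O)c1ccccc1)C(O[Li])([Si](C)(C)C)CC/C=C(C)/CC[C@@H]1OC1(C)C
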